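## The problem

The target 23 is a (2R,3R)-dihydroflavonol: ring C (O1, C2, C3, C4, C4a, C8a) is a chroman-4-one fused to benzene ring A, C2 carries aryl ring B, C3 a hydroxyl, and C8, C3′ and C5′ each carry a 3-methylbut-2-enyl (prenyl) group. The only stereocentres are C2 and C3, vicinal and trans; attack on a C3=C4 enol derivative anti to the C2 aryl group gives the trans isomer, which is also the more stable one, so C2 can control C3 and only C2 has to be set absolutely. Both centres are fragile: C2 is a benzylic aryl-ether carbon β to the ketone, so base opens ring C by retro-oxa-Michael reaction and racemises it, while C3 is enolisable and the α-ketol is easily dehydrogenated to a flavonol. Each prenyl group sits ortho to a phenol oxygen (O7 for C8, O4′ for C3′ and C5′), so acid closes it onto that oxygen as a chroman, electrophilic oxidants epoxidise the trisubstituted alkenes, and hydrogenolysis is excluded. Direct C-prenylation of the phenols would give O/C and positional mixtures, and a prenyl ether would undergo Claisen rearrangement with allylic inversion to the wrong (1,1-dimethylallyl) isomer. The enabling feature is that C8, C3′ and C5′ bear three identical CH2–CH=C(CH3)2 units. Their C2″=C3″ bonds can be made last from three allyl groups, which Claisen rearrangement places exactly ortho to O7 and O4′ and whose terminal alkenes survive the oxidation that installs the C3 hydroxyl.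

## Retrosynthesis

**23 ⇒ 22 (two O–Si bonds).** The last operation is removal of the phenol protecting groups from 22. Silyl ethers are chosen because buffered fluoride is the one deprotection that avoids acid (chroman formation), hydrogen (alkene reduction) and strong base (ring opening at C2). O7 is para to the C4 carbonyl, so its silyl ether is a vinylogous silyl ester; it is made triisopropylsilyl (TIPS) to survive aqueous base and HCl earlier. O4′ is shielded by two ortho substituents and tert-butyldimethylsilyl (TBS) suffices.

**22 ⇒ 20 + 21 (three C2″=C3″ double bonds).** All three prenyl alkenes are cut at once, leading to the triallyl dihydroflavonol 20 and three molecules of 2-methylbut-2-ene 21. The neighbouring cut, the three aryl–CH2 bonds, would mean phenol prenylation without regiocontrol. Carrying prenyl groups from the start would expose trisubstituted alkenes to the C3 oxidation. Compound 20 has the full ring system and both stereocentres but only oxidation-tolerant terminal alkenes. The forward reaction must cap three alkenes completely without double-bond migration and without touching C2, C3 or the free hydroxyl.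

**20 ⇒ 18 ⇒ 17 (C3–O bond).** The C3 hydroxyl is removed to give flavanone 17 by way of its trimethylsilyl enol ether 18. This is preferred to building C2 and C3 together, because the existing C2 centre directs the oxidant anti to the aryl group, so no second absolute stereocontrol is needed. The silyl enol ether is made by soft enolisation rather than through a metal enolate, which could open ring C. The oxidant must select the enol ether over three monosubstituted alkenes.

**17 ⇒ 16 + 10 (C2–C1′ bond).** Cutting the bond between C2 and ring B divides the molecule into two achiral halves of similar size, chromone 16 and arylboronic acid 10. A conjugate addition catalysed by [RhCl(C2H4)2]2 with a chiral diene ligand sets C2 catalytically. The alternative, oxa-Michael closure of a chalcone, gives weaker enantiocontrol and needs base. The forward step must select one face of C2=C3, tolerate three allyl groups and use little base.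

**16 ⇒ 14 ⇒ 13 ⇒ 12 ⇒ 11 + 2 (ring C carbons, O–Si, C8–CH2, O–allyl).** C2 of the chromone is a one-carbon unit condensed onto the acetyl group of 14. The TIPS group is placed on the unchelated phenol of 13. The C8 allyl group of 13 comes from Claisen rearrangement of allyl ether 12, which is made from 2,4-dihydroxyacetophenone 11 and allyl bromide 2. The chelated 2-hydroxyl gives site selectivity in both the allylation and the silylation.

**10 ⇒ 7 ⇒ 6 ⇒ 5 ⇒ 4 ⇒ 3 ⇒ 1 + 2 (C–B, O–Si, two C–CH2, two O–allyl).** The boronic acid comes from bromide 7 by bromine–lithium exchange, and 7 from phenol 6 by silylation. Two rounds of O-allylation and Claisen rearrangement (6 from 5, 5 from 4, 4 from 3) lead back to 4-bromophenol 1 and allyl bromide 2. The bromine blocks the para position, so each rearrangement can only go ortho.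

## Roads not taken

Alternative 1: ring C closed at O1–C8a by intramolecular SNAr. The cut is the aryl ether bond. In the forward step the benzylic alkoxide of the open-chain fluoro ketone A1 (KN(SiMe3)2) would displace fluoride ortho to the ketone and give chromanone A2 with retention at C2 and C3.
- Merits: both stereocentres are made in an acyclic aldol-type precursor and carried into the ring unchanged. No oxidation is needed next to alkenes, and the C3 oxygen arrives protected. In these respects it is better than the chosen plan.
- Weak points: the alkoxide of A1 is an aldolate and can fragment by retro-aldol reaction, and the C–H between the carbonyl and the benzyloxy group is acidic, so the strong base threatens both centres. The fluorine is flanked by the acyl carbon and the prenylated carbon, and the silyloxy group para to the acyl carbon weakens the activation. A1 needs an auxiliary-controlled anti glycolate aldol reaction, and its fluorinated ring A half must already carry the prenyl group. The prenyl groups are present throughout, including an oxidative removal of the 4-methoxybenzyl group from A2.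
- Comparison: the chosen plan sets C2 by catalysis and C3 by substrate control from two simple achiral halves, and keeps the sensitive alkenes out of every step but the last two.

Alternative 2: ring A as a cyclohexanedione, acylation and epoxide opening, late aromatisation. The cuts are C4–C4a and O1–C2. The trans-epoxy amide A3 would acylate the lithium α′-enolate of silyloxy enone A4, in which ring A is still at the cyclohexane-1,3-dione oxidation level. BF3·OEt2 would then let the enolised diketone oxygen open the epoxide at the benzylic carbon with inversion, giving tetrahydrochromenone A5. Ring A must then be dehydrogenated.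
- Merits: the ring A substitution pattern is unambiguous, with no Claisen regioisomer and no high-temperature step. One enantiopure epoxide supplies both stereocentres and two bonds form in one flask. On these counts it is the more elegant plan.
- Weak points: acylation creates a C–H more acidic than that of A4, which quenches enolate, and the enolate can attack the epoxide of A3 instead of its amide. Lewis-acid opening next to an electron-rich 4-silyloxyphenyl group proceeds through a benzylic cation, which erodes the inversion and invites 1,2-acyl shift. The final dehydrogenation of A5 must spare three prenyl groups and an α-ketol that itself oxidises to a flavonol.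
- Comparison: the chosen plan is longer in the ring A branch, but every step has close precedent and the mildest steps come last.

Alternative 3: ring C closed at C4–C4a by Parham cyclisation. Bromine–lithium exchange on aryl ether amide A6 with t-BuLi, then attack of the aryllithium on the N-methoxy-N-methyl amide, would give chromanone A7.
- Merits: the ring closure does not involve C2 or C3, the chelated tetrahedral intermediate prevents over-addition, and A7 is one desilylation from the target. That end-game is as short as the chosen one and needs no oxidation.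
- Weak points: the difficulty moves into A6. Its benzylic aryl ether must be made stereospecifically from a phenol flanked by bromine and a prenyl group at an electron-rich benzylic carbon, where ionisation competes. The amide α-hydrogen of A6 is acidic and has an aryloxide β to the carbonyl, so β-elimination competes with the exchange. The 6-bromo-2-prenylphenoxy unit of A6 needs its own regiocontrolled synthesis, and the prenyl groups are exposed throughout.
- Comparison: the chosen plan forms the C2 centre catalytically on a closed ring, which A6 cannot match without a longer linear sequence.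

Against all three, the chosen plan has to accept two noble-metal steps, a chiral diene ligand, three thermal rearrangements and one oxidation in the presence of terminal alkenes.

Key step: step 14

Assumption: the sense of induction of the diene ligand with chromone 16 is taken to parallel that with cyclohex-2-enone, which predicts the (S,S)-ligand for the (2S)-flavanone; if it proves opposite, the (R,R)-ligand is used with no other change.

## Route

Step 1
Reactants: 1 4-bromophenol; 2 allyl bromide
Product: 3 1-(allyloxy)-4-bromobenzene
Conditions: K2CO3, acetone, reflux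
Reagents that add atoms: none
Why: Williamson ether synthesis; the phenoxide is alkylated cleanly on oxygen by SN2 displacement of bromide.

Step 2
Reactants: 3 1-(allyloxy)-4-bromobenzene
Product: 4 2-allyl-4-bromophenol
Conditions: N,N-diethylaniline, 200 °C
Reagents that add atoms: none
Why: Aromatic Claisen rearrangement ([3,3] shift, then tautomerisation); bromine blocks the para position, so the allyl group ends ortho to oxygen.

Step 3
Reactants: 4 2-allyl-4-bromophenol; 2 allyl bromide
Product: 5 2-allyl-1-(allyloxy)-4-bromobenzene
Conditions: K2CO3, acetone, reflux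
Reagents that add atoms: none
Why: Second Williamson ether synthesis; the ortho allyl group does not interfere.

Step 4
Reactants: 5 2-allyl-1-(allyloxy)-4-bromobenzene
Product: 6 2,6-diallyl-4-bromophenol
Conditions: N,N-diethylaniline, 200 °C
Reagents that add atoms: none
Why: Second aromatic Claisen rearrangement; one ortho carbon is free and the para carbon is blocked, so only the 2,6-diallyl phenol can form.

Step 5
Reactants: 6 2,6-diallyl-4-bromophenol
Product: 7 (2,6-diallyl-4-bromophenoxy)(tert-butyl)dimethylsilane
Conditions: TBSCl, imidazole, DMF, 40 °C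
Reagents that add atoms: tert-butyldimethylsilyl chloride, CC(C)(C)[Si](C)(C)Cl
Why: Phenol silylation; the two flanking allyl groups slow it but later shield this silyl ether from the aqueous base of step 11.

Step 6
Reactants: 7 (2,6-diallyl-4-bromophenoxy)(tert-butyl)dimethylsilane
Product: 10 [3,5-diallyl-4-(tert-butyldimethylsilyloxy)phenyl]boronic acid, via aryllithium 8 (not isolated), via lithium triisopropoxyborate 9 (not isolated)
Conditions: n-BuLi, THF, −78 °C; B(OiPr)3, −78 °C to rt; then 1 M aq. HCl
Reagents that add atoms: triisopropyl borate, CC(C)OB(OC(C)C)OC(C)C; water, O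
Why: Lithiation–borylation; bromine–lithium exchange at −78 °C is much faster than deprotonation of the benzylic allylic CH2 groups, and hydrolysis of the borate complex gives the boronic acid.

Step 7
Reactants: 11 2,4-dihydroxyacetophenone; 2 allyl bromide
Product: 12 1-[4-(allyloxy)-2-hydroxyphenyl]ethanone
Conditions: K2CO3, acetone, reflux
Reagents that add atoms: none
Why: Site-selective Williamson ether synthesis; the 2-hydroxyl is hydrogen-bonded to the acetyl group, so only the 4-hydroxyl is alkylated.

Step 8
Reactants: 12 1-[4-(allyloxy)-2-hydroxyphenyl]ethanone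
Product: 13 1-(3-allyl-2,4-dihydroxyphenyl)ethanone
Conditions: N,N-diethylaniline, 200–210 °C
Reagents that add atoms: none
Why: Aromatic Claisen rearrangement; in chelated 2,4-dioxygenated acetophenones the allyl group migrates mainly to C3 between the two oxygens, and the minor 5-allyl isomer would be separated here.

Step 9
Reactants: 13 1-(3-allyl-2,4-dihydroxyphenyl)ethanone
Product: 14 1-[3-allyl-2-hydroxy-4-(triisopropylsilyloxy)phenyl]ethanone
Conditions: TIPSCl, imidazole, DMF, rt
Reagents that add atoms: triisopropylsilyl chloride, CC(C)[Si](Cl)(C(C)C)C(C)C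
Why: Selective silylation of the unchelated 4-hydroxyl; TIPS is used because this oxygen becomes para to the C4 carbonyl and must resist HCl in step 10 and aqueous base in step 11.

Step 10
Reactants: 14 1-[3-allyl-2-hydroxy-4-(triisopropylsilyloxy)phenyl]ethanone
Product: 16 8-allyl-7-(triisopropylsilyloxy)-4H-chromen-4-one, via enaminone 15 (not isolated)
Conditions: Me2NCH(OMe)2, toluene, 100 °C; then conc. HCl, CH2Cl2, 40 °C
Reagents that add atoms: N,N-dimethylformamide dimethyl acetal, COC(OC)N(C)C
Why: Enaminone route to chromones; condensation at the methyl ketone, then acid-promoted conjugate addition of the phenol and loss of dimethylamine closes the pyranone ring.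

Step 11
Reactants: 16 8-allyl-7-(triisopropylsilyloxy)-4H-chromen-4-one; 10 [3,5-diallyl-4-(tert-butyldimethylsilyloxy)phenyl]boronic acid
Product: 17 (2S)-8-allyl-2-[3,5-diallyl-4-(tert-butyldimethylsilyloxy)phenyl]-7-(triisopropylsilyloxy)chroman-4-one
Conditions: [RhCl(C2H4)2]2 (2.5 mol %), (S,S)-2,5-diphenylbicyclo[2.2.2]octa-2,5-diene (5.5 mol %), aq. KOH (0.3 equiv), toluene–H2O, 30 °C
Reagents that add atoms: none
Why: Hayashi–Miyaura asymmetric 1,4-addition of an arylboronic acid to a chromone: transmetalation, face-selective insertion of C2=C3 into the aryl–Rh bond and protonolysis of the Rh enolate; the chiral diene selects the face and sets C2 as S, which is the spatial arrangement of C2 in the target, and the low base loading and temperature limit retro-oxa-Michael opening.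

Step 12
Reactants: 17 (2S)-8-allyl-2-[3,5-diallyl-4-(tert-butyldimethylsilyloxy)phenyl]-7-(triisopropylsilyloxy)chroman-4-one
Product: 18 (2S)-8-allyl-2-[3,5-diallyl-4-(tert-butyldimethylsilyloxy)phenyl]-7-(triisopropylsilyloxy)-4-(trimethylsilyloxy)-2H-chromene
Conditions: TMSOTf, Et3N, CH2Cl2, 0 °C
Reagents that add atoms: trimethylsilyl trifluoromethanesulfonate, C[Si](C)(C)OS(=O)(=O)C(F)(F)F
Why: Silyl enol ether formation by soft enolisation (O-silylation, then deprotonation at C3 by the amine); no free enolate is formed, so ring C cannot open by elimination and C2 is preserved.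

Step 13
Reactants: 18 (2S)-8-allyl-2-[3,5-diallyl-4-(tert-butyldimethylsilyloxy)phenyl]-7-(triisopropylsilyloxy)-4-(trimethylsilyloxy)-2H-chromene
Product: 20 (2R,3R)-8-allyl-2-[3,5-diallyl-4-(tert-butyldimethylsilyloxy)phenyl]-3-hydroxy-7-(triisopropylsilyloxy)chroman-4-one, via silyloxy epoxide 19 (not isolated)
Conditions: DMDO (1.1 equiv), acetone–CH2Cl2, −78 to −30 °C; then 10% aq. citric acid, MeOH, 0 °C
Reagents that add atoms: dimethyldioxirane, CC1(C)OO1
Why: Rubottom oxidation; the electron-rich silyl enol ether is epoxidised far faster than the three monosubstituted alkenes and from the face anti to the C2 aryl group, and mild acid opens the silyloxy epoxide to the trans α-hydroxy ketone, so C2 sets C3 as R (the descriptor of C2 changes from S to R by priority only).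

Step 14
Reactants: 20 (2R,3R)-8-allyl-2-[3,5-diallyl-4-(tert-butyldimethylsilyloxy)phenyl]-3-hydroxy-7-(triisopropylsilyloxy)chroman-4-one; 21 2-methylbut-2-ene (three molecules are consumed per molecule of 20, one for each allyl group; used in large excess as co-solvent)
Product: 22 (2R,3R)-2-[4-(tert-butyldimethylsilyloxy)-3,5-bis(3-methylbut-2-enyl)phenyl]-3-hydroxy-8-(3-methylbut-2-enyl)-7-(triisopropylsilyloxy)chroman-4-one
Conditions: second-generation Grubbs catalyst (H2IMes)(PCy3)Cl2Ru=CHPh (2 × 5 mol %), 2-methylbut-2-ene–CH2Cl2 (1:1), 40 °C, sealed vessel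
Reagents that add atoms: 2-methylbut-2-ene (the second and third molecules of 21, which supply the isopropylidene units of the second and third prenyl groups), CC=C(C)C
Why: Threefold olefin cross-metathesis, which consumes three molecules of 21 and releases three of propene: the Ru=CHPh unit of the catalyst enters at a terminal allyl alkene by [2+2] cycloaddition and cycloreversion, and the resulting alkylidenes exchange with 2-methylbut-2-ene, which hands an isopropylidene unit to each ArCH2CH= terminus while its ethylidene half leaves with the terminal CH2 of the allyl group as propene. The closest known reaction is the conversion of ortho-allylphenol derivatives into prenylarenes with 2-methylbut-2-ene and the same catalyst. No ring closes: the C3′ and C5′ arms are meta to each other and the C8 arm is remote, so ring-closing metathesis between arms is geometrically excluded. No stereocentre is formed, and the neutral medium leaves C2 (no retro-oxa-Michael) and C3 (no enolisation) untouched. The selectivity needed is complete and uniform capping of three monosubstituted alkenes; these are the fast-reacting alkene class, whereas the trisubstituted prenyl products are almost inert, so each arm is capped once and stays capped. Arms that first receive an ethylidene unit are still 1,2-disubstituted and re-enter the cycle until they carry the isopropylidene, and the large excess of the volatile partner suppresses coupling between arms. The ketone, the free C3 hydroxyl and both aryl silyl ethers are spectators, and a moderate temperature with a second catalyst charge instead of long heating limits Ru–H-mediated migration of allyl to propenyl.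

Step 15
Reactants: 22 (2R,3R)-2-[4-(tert-butyldimethylsilyloxy)-3,5-bis(3-methylbut-2-enyl)phenyl]-3-hydroxy-8-(3-methylbut-2-enyl)-7-(triisopropylsilyloxy)chroman-4-one
Product: 23 (2R,3R)-3,7-dihydroxy-2-[4-hydroxy-3,5-bis(3-methylbut-2-enyl)phenyl]-8-(3-methylbut-2-enyl)chroman-4-one
Conditions: Bu4NF, AcOH (1:1), THF, 0 °C to rt
Reagents that add atoms: none
Why: Fluoride-mediated desilylation of both aryl silyl ethers; acetic acid buffers the phenoxides so that ring opening at C2, epimerisation at C3 and acid-induced chroman formation from the prenyl groups are all avoided.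

## Compound list

1 | 4-bromophenol | Oc1ccc(Br)cc1 | starting material
2 | allyl bromide (3-bromoprop-1-ene) | C=CCBr | starting material
3 | 1-(allyloxy)-4-bromobenzene | C=CCOc1ccc(Br)cc1 | intermediate
4 | 2-allyl-4-bromophenol | C=CCc1cc(Br)ccc1O | intermediate
5 | 2-allyl-1-(allyloxy)-4-bromobenzene | C=CCOc1ccc(Br)cc1CC=C | intermediate
6 | 2,6-diallyl-4-bromophenol | C=CCc1cc(Br)cc(CC=C)c1O | intermediate
7 | (2,6-diallyl-4-bromophenoxy)(tert-butyl)dimethylsilane | C=CCc1cc(Br)cc(CC=C)c1O[Si](C)(C)C(C)(C)C | intermediate
8 | [3,5-diallyl-4-(tert-butyldimethylsilyloxy)phenyl]lithium | [Li]c1cc(CC=C)c(O[Si](C)(C)C(C)(C)C)c(CC=C)c1 | intermediate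
9 | lithium [3,5-diallyl-4-(tert-butyldimethylsilyloxy)phenyl]triisopropoxyborate | [Li+].CC(C)O[B-](OC(C)C)(OC(C)C)c1cc(CC=C)c(O[Si](C)(C)C(C)(C)C)c(CC=C)c1 | intermediate
10 | [3,5-diallyl-4-(tert-butyldimethylsilyloxy)phenyl]boronic acid | OB(O)c1cc(CC=C)c(O[Si](C)(C)C(C)(C)C)c(CC=C)c1 | intermediate
11 | 2,4-dihydroxyacetophenone | CC(=O)c1ccc(O)cc1O | starting material
12 | 1-[4-(allyloxy)-2-hydroxyphenyl]ethanone | CC(=O)c1ccc(OCC=C)cc1O | intermediate
13 | 1-(3-allyl-2,4-dihydroxyphenyl)ethanone | CC(=O)c1ccc(O)c(CC=C)c1O | intermediate
14 | 1-[3-allyl-2-hydroxy-4-(triisopropylsilyloxy)phenyl]ethanone | CC(=O)c1ccc(O[Si](C(C)C)(C(C)C)C(C)C)c(CC=C)c1O | intermediate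
15 | (E)-1-[3-allyl-2-hydroxy-4-(triisopropylsilyloxy)phenyl]-3-(dimethylamino)prop-2-en-1-one | CN(C)/C=C/C(=O)c1ccc(O[Si](C(C)C)(C(C)C)C(C)C)c(CC=C)c1O | intermediate
16 | 8-allyl-7-(triisopropylsilyloxy)-4H-chromen-4-one | O=c1ccoc2c(CC=C)c(O[Si](C(C)C)(C(C)C)C(C)C)ccc12 | intermediate
17 | (2S)-8-allyl-2-[3,5-diallyl-4-(tert-butyldimethylsilyloxy)phenyl]-7-(triisopropylsilyloxy)chroman-4-one | O=C1c2ccc(O[Si](C(C)C)(C(C)C)C(C)C)c(CC=C)c2O[C@H](c2cc(CC=C)c(O[Si](C)(C)C(C)(C)C)c(CC=C)c2)C1 | intermediate
18 | (2S)-8-allyl-2-[3,5-diallyl-4-(tert-butyldimethylsilyloxy)phenyl]-7-(triisopropylsilyloxy)-4-(trimethylsilyloxy)-2H-chromene | C[Si](C)(C)OC1=C[C@@H](c2cc(CC=C)c(O[Si](C)(C)C(C)(C)C)c(CC=C)c2)Oc2c(CC=C)c(O[Si](C(C)C)(C(C)C)C(C)C)ccc12 | intermediate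
19 | (2R,3R,4R)-8-allyl-2-[3,5-diallyl-4-(tert-butyldimethylsilyloxy)phenyl]-3,4-epoxy-7-(triisopropylsilyloxy)-4-(trimethylsilyloxy)chroman, epoxide oxygen trans to the C2 aryl group | C[Si](C)(C)O[C@@]12O[C@@H]1[C@@H](c1cc(CC=C)c(O[Si](C)(C)C(C)(C)C)c(CC=C)c1)Oc1c(CC=C)c(O[Si](C(C)C)(C(C)C)C(C)C)ccc12 | intermediate
20 | (2R,3R)-8-allyl-2-[3,5-diallyl-4-(tert-butyldimethylsilyloxy)phenyl]-3-hydroxy-7-(triisopropylsilyloxy)chroman-4-one | O=C1c2ccc(O[Si](C(C)C)(C(C)C)C(C)C)c(CC=C)c2O[C@H](c2cc(CC=C)c(O[Si](C)(C)C(C)(C)C)c(CC=C)c2)[C@H]1O | intermediate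
21 | 2-methylbut-2-ene | CC=C(C)C | starting material
22 | (2R,3R)-2-[4-(tert-butyldimethylsilyloxy)-3,5-bis(3-methylbut-2-enyl)phenyl]-3-hydroxy-8-(3-methylbut-2-enyl)-7-(triisopropylsilyloxy)chroman-4-one | O=C1c2ccc(O[Si](C(C)C)(C(C)C)C(C)C)c(CC=C(C)C)c2O[C@H](c2cc(CC=C(C)C)c(O[Si](C)(C)C(C)(C)C)c(CC=C(C)C)c2)[C@H]1O | intermediate
23 | (2R,3R)-3,7-dihydroxy-2-[4-hydroxy-3,5-bis(3-methylbut-2-enyl)phenyl]-8-(3-methylbut-2-enyl)chroman-4-one (CNP0316331.1) | CC(C)=CCc1cc([C@H]2Oc3c(ccc(O)c3CC=C(C)C)C(=O)[C@@H]2O)cc(CC=C(C)C)c1O | target

## Step count and risk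

Total: 15 steps. Longest linear sequence: 11 steps (steps 1–6, then 11–15, from 4-bromophenol). The ring A branch (steps 7–10) has 4 steps.

**Step 14 (key step).**
- What may go wrong: non-uniform capping, with some arms left as allyl or stopped at the but-2-enyl stage; migration of allyl to propenyl by Ru–H species, followed by chain-shortening metathesis; slowing of the catalyst by chelation to the α-ketol. With three arms, any of these gives mixtures that are hard to separate.
- Fallback: the metathesis is moved one stage back, to flavanone 17, which has no α-ketol and tolerates repeated treatment. With 21 (again three molecules consumed per molecule of substrate) and the same catalyst it would give (2S)-2-[4-(tert-butyldimethylsilyloxy)-3,5-bis(3-methylbut-2-enyl)phenyl]-8-(3-methylbut-2-enyl)-7-(triisopropylsilyloxy)chroman-4-one F1. DMDO is no longer acceptable beside trisubstituted alkenes, so the hydroxyl is introduced differently. KN(SiMe3)2 in THF at −78 °C would give potassium (2S)-2-[4-(tert-butyldimethylsilyloxy)-3,5-bis(3-methylbut-2-enyl)phenyl]-8-(3-methylbut-2-enyl)-7-(triisopropylsilyloxy)-2H-chromen-4-olate F2, which is oxidised with 2-(phenylsulfonyl)-3-phenyloxaziridine and quenched cold with AcOH. This reagent does not epoxidise alkenes. The sequence returns to the route at 22.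

**Step 11.**
- What may go wrong: slow insertion, because the 7-silyloxy group makes the chromone a poor acceptor, so protodeboronation of the electron-rich boronic acid competes; base-induced ring opening of the product, which erodes the enantiomeric purity; insufficient or reversed facial selectivity.
- Fallback: a chalcone epoxide route that sets out from 14 and from aryllithium 8 and returns at 20, bypassing 16–19.
  - Quenching 8 with DMF would give 3,5-diallyl-4-(tert-butyldimethylsilyloxy)benzaldehyde F3.
  - Ketone 14 is protected (NaH, MOMCl, THF) as 1-[3-allyl-2-(methoxymethoxy)-4-(triisopropylsilyloxy)phenyl]ethanone F4.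
  - A directed aldol condensation (LiN(SiMe3)2, THF, −78 °C; then MsCl, Et3N) would give (E)-1-[3-allyl-2-(methoxymethoxy)-4-(triisopropylsilyloxy)phenyl]-3-[3,5-diallyl-4-(tert-butyldimethylsilyloxy)phenyl]prop-2-en-1-one F5.
  - Juliá–Colonna epoxidation (poly-L-leucine, urea–H2O2, DBU, THF) is nucleophilic and cannot touch the allyl groups. It would give [3-allyl-2-(methoxymethoxy)-4-(triisopropylsilyloxy)phenyl][(2R,3S)-3-[3,5-diallyl-4-(tert-butyldimethylsilyloxy)phenyl]oxiran-2-yl]methanone F6.
  - HCl in MeOH–THF removes the methoxymethyl group, and the freed phenol opens the epoxide at the benzylic carbon (6-endo, inversion) to give 20. The C3 configuration comes from the epoxide, and the trans preference corrects C2 if the opening is partly ionic.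

**Step 13.**
- What may go wrong: hydrolysis of the labile enol ether back to 17 before it is oxidised; competing epoxidation of an allyl group or oxidation of the electron-rich ring B if excess oxidant or higher temperature is needed; loss of trans selectivity.
- Fallback: direct enolate hydroxylation of 17. KN(SiMe3)2 in THF at −78 °C would give potassium (2S)-8-allyl-2-[3,5-diallyl-4-(tert-butyldimethylsilyloxy)phenyl]-7-(triisopropylsilyloxy)-2H-chromen-4-olate F7, which is treated at that temperature with 2-(phenylsulfonyl)-3-phenyloxaziridine and quenched cold with AcOH. Oxygen is transferred only to the enolate carbon, anti to the C2 aryl group. The sequence returns at 20.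

**Step 15.**
- What may go wrong: phenoxide formed on desilylation opens ring C (racemisation at C2), epimerises C3 or allows air oxidation to the flavonol; the 4′-silyl ether, flanked by two prenyl groups, cleaves slowly and invites forcing conditions that the prenyl groups or the α-ketol do not tolerate.
- Fallback: the order of the last two operations is reversed. At the triallyl stage acid is harmless, so 20 is desilylated with aqueous HF in MeCN to (2R,3R)-8-allyl-2-(3,5-diallyl-4-hydroxyphenyl)-3,7-dihydroxychroman-4-one F8. The triple cross-metathesis with 21 (three molecules consumed per molecule of F8) and second-generation Grubbs catalyst (H2IMes)(PCy3)Cl2Ru=CHPh, which tolerates free phenols, is then run on F8 and gives 23 directly.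

## Further compounds

F1 | step 14 | (2S)-2-[4-(tert-butyldimethylsilyloxy)-3,5-bis(3-methylbut-2-enyl)phenyl]-8-(3-methylbut-2-enyl)-7-(triisopropylsilyloxy)chroman-4-one | O=C1c2ccc(O[Si](C(C)C)(C(C)C)C(C)C)c(CC=C(C)C)c2O[C@H](c2cc(CC=C(C)C)c(O[Si](C)(C)C(C)(C)C)c(CC=C(C)C)c2)C1
F2 | step 14 | potassium (2S)-2-[4-(tert-butyldimethylsilyloxy)-3,5-bis(3-methylbut-2-enyl)phenyl]-8-(3-methylbut-2-enyl)-7-(triisopropylsilyloxy)-2H-chromen-4-olate | [K+].[O-]C1=C[C@@H](c2cc(CC=C(C)C)c(O[Si](C)(C)C(C)(C)C)c(CC=C(C)C)c2)Oc2c(CC=C(C)C)c(O[Si](C(C)C)(C(C)C)C(C)C)ccc12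
F3 | step 11 | 3,5-diallyl-4-(tert-butyldimethylsilyloxy)benzaldehyde | O=Cc1cc(CC=C)c(O[Si](C)(C)C(C)(C)C)c(CC=C)c1
F4 | step 11 | 1-[3-allyl-2-(methoxymethoxy)-4-(triisopropylsilyloxy)phenyl]ethanone | CC(=O)c1ccc(O[Si](C(C)C)(C(C)C)C(C)C)c(CC=C)c1OCOC
F5 | step 11 | (E)-1-[3-allyl-2-(methoxymethoxy)-4-(triisopropylsilyloxy)phenyl]-3-[3,5-diallyl-4-(tert-butyldimethylsilyloxy)phenyl]prop-2-en-1-one | COCOc1c(CC=C)c(O[Si](C(C)C)(C(C)C)C(C)C)ccc1C(=O)/C=C/c1cc(CC=C)c(O[Si](C)(C)C(C)(C)C)c(CC=C)c1
F6 | step 11 | [3-allyl-2-(methoxymethoxy)-4-(triisopropylsilyloxy)phenyl][(2R,3S)-3-[3,5-diallyl-4-(tert-butyldimethylsilyloxy)phenyl]oxiran-2-yl]methanone | COCOc1c(CC=C)c(O[Si](C(C)C)(C(C)C)C(C)C)ccc1C(=O)[C@@H]1O[C@H]1c1cc(CC=C)c(O[Si](C)(C)C(C)(C)C)c(CC=C)c1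
F7 | step 13 | potassium (2S)-8-allyl-2-[3,5-diallyl-4-(tert-butyldimethylsilyloxy)phenyl]-7-(triisopropylsilyloxy)-2H-chromen-4-olate | [K+].[O-]C1=C[C@@H](c2cc(CC=C)c(O[Si](C)(C)C(C)(C)C)c(CC=C)c2)Oc2c(CC=C)c(O[Si](C(C)C)(C(C)C)C(C)C)ccc12
F8 | step 15 | (2R,3R)-8-allyl-2-(3,5-diallyl-4-hydroxyphenyl)-3,7-dihydroxychroman-4-one | O=C1c2ccc(O)c(CC=C)c2O[C@H](c2cc(CC=C)c(O)c(CC=C)c2)[C@H]1O
A1 | alternative 1 | (2R,3R)-1-[2-fluoro-3-(3-methylbut-2-enyl)-4-(triisopropylsilyloxy)phenyl]-3-hydroxy-2-(4-methoxybenzyloxy)-3-[3,5-bis(3-methylbut-2-enyl)-4-(triisopropylsilyloxy)phenyl]propan-1-one | O=C(c1ccc(O[Si](C(C)C)(C(C)C)C(C)C)c(CC=C(C)C)c1F)[C@H](OCc1ccc(OC)cc1)[C@H](O)c1cc(CC=C(C)C)c(O[Si](C(C)C)(C(C)C)C(C)C)c(CC=C(C)C)c1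
A2 | alternative 1 | (2R,3R)-3-(4-methoxybenzyloxy)-8-(3-methylbut-2-enyl)-2-[3,5-bis(3-methylbut-2-enyl)-4-(triisopropylsilyloxy)phenyl]-7-(triisopropylsilyloxy)chroman-4-one | O=C1c2ccc(O[Si](C(C)C)(C(C)C)C(C)C)c(CC=C(C)C)c2O[C@H](c2cc(CC=C(C)C)c(O[Si](C(C)C)(C(C)C)C(C)C)c(CC=C(C)C)c2)[C@H]1OCc1ccc(OC)cc1
A3 | alternative 2 | [(2R,3S)-3-[4-(tert-butyldimethylsilyloxy)-3,5-bis(3-methylbut-2-enyl)phenyl]oxiran-2-yl](morpholin-4-yl)methanone | O=C(N1CCOCC1)[C@@H]1O[C@H]1c1cc(CC=C(C)C)c(O[Si](C)(C)C(C)(C)C)c(CC=C(C)C)c1
A4 | alternative 2 | 2-(3-methylbut-2-enyl)-3-(triisopropylsilyloxy)cyclohex-2-en-1-one | O=C1CCCC(O[Si](C(C)C)(C(C)C)C(C)C)=C1CC=C(C)C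
A5 | alternative 2 | (2R,3R)-2-[4-(tert-butyldimethylsilyloxy)-3,5-bis(3-methylbut-2-enyl)phenyl]-3-hydroxy-8-(3-methylbut-2-enyl)-7-(triisopropylsilyloxy)-2,3,5,6-tetrahydro-4H-chromen-4-one | O=C1C2=C(C(CC=C(C)C)=C(O[Si](C(C)C)(C(C)C)C(C)C)CC2)O[C@H](c2cc(CC=C(C)C)c(O[Si](C)(C)C(C)(C)C)c(CC=C(C)C)c2)[C@H]1O
A6 | alternative 3 | (2R,3R)-3-[6-bromo-3-(tert-butyldimethylsilyloxy)-2-(3-methylbut-2-enyl)phenoxy]-2-(tert-butyldimethylsilyloxy)-3-[4-(tert-butyldimethylsilyloxy)-3,5-bis(3-methylbut-2-enyl)phenyl]-N-methoxy-N-methylpropanamide | CON(C)C(=O)[C@H](O[Si](C)(C)C(C)(C)C)[C@H](Oc1c(Br)ccc(O[Si](C)(C)C(C)(C)C)c1CC=C(C)C)c1cc(CC=C(C)C)c(O[Si](C)(C)C(C)(C)C)c(CC=C(C)C)c1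
A7 | alternative 3 | (2R,3R)-3,7-bis(tert-butyldimethylsilyloxy)-2-[4-(tert-butyldimethylsilyloxy)-3,5-bis(3-methylbut-2-enyl)phenyl]-8-(3-methylbut-2-enyl)chroman-4-one | O=C1c2ccc(O[Si](C)(C)C(C)(C)C)c(CC=C(C)C)c2O[C@H](c2cc(CC=C(C)C)c(O[Si](C)(C)C(C)(C)C)c(CC=C(C)C)c2)[C@H]1O[Si](C)(C)C(C)(C)C
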